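The runs are simulated on assumed constants; noise was put on by code.

Early in the flask the gas is still going into solution, for at the start none of it is there, while the second nucleophile stands at its full 1.00 M from the first moment, so I build the flask up one process at a time.

| flask | starting material | second nucleophile | gas | remark | time |
|---|---|---|---|---|---|
| delta | 0.50 M | 0.50 M | 200 mM (held) | run made earlier |  |
| epsilon | 0.50 M | 2 M | 200 mM (held) | run made earlier |  |
| flask | 0.50 M | 1.00 M | 200 mM (held) |  | 5.0 h |

- delta (time / h: other capture product / %, target / %): 0.833: 1.5, 6.6; 1.50: 3.4, 10.1; 2.50: 4.5, 15.0; 3.00: 5.9, 18.0; 4.00: 5.6, 21.7; 5.00: 7.3, 23.4; 6.00: 8.1, 26.8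
- epsilon (time / h: other capture product / %, target / %): 0.500: 3.8, 2.2; 0.667: 3.8, 4.0; 1.00: 7.2, 5.7; 1.50: 10.5, 7.3; 2.50: 15.3, 11.5; 4.00: 19.7, 15.8; 6.00: 23.3, 19.2

(standard deviation of a reading: 0.5 percentage points)

- at the start none of the gas is in solution

- share of other capture product in other capture product plus target at 12 min
- share of other capture product in other capture product plus target at 1.0 h
- share of other capture product in other capture product plus target at 5.0 h
- which of other capture product and target there is more of at 5.0 h

First I take the main step alone: one intermediate, shared by two captures, with the gas at its held level. The ratio of other capture product to target should then follow the second nucleophile, and the last readings of the two runs test this: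

delta: s = 8.1% / 26.8% / 0.50 M = 0.604 /M

epsilon: s = 23.3% / 19.2% / 2 M = 0.607 /M

mean: s = 0.606 /M

I carry this s, the ratio of other capture product to target per unit concentration of second nucleophile at held gas, a selectivity factor. For the flask I reckon:

ρ = s × 1.00 M = 0.606

share = ρ / (1 + ρ) = 37.7%

Next I add the loss of second nucleophile, working with the fraction left. Reckoned from the other capture product read, it is 91.9% in delta and 94.2% in epsilon at 6.00 h, so I treat its concentration as nearly constant, the pseudo-first-order picture.

Then I add the dissolving gas, which should push the earliest share above my 37.7%. I do not size this from the readings: the ratios read in epsilon, 1.73 at 0.500 h and 0.950 at 0.667 h, lie either side of the 1.21 that s gives for that run. I therefore commit to 37.7% at 5.0 h, with target ahead, and at 12 min to a higher share of unknown size.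

The forecast gives 42% at 12 min, 38.5% at 1.0 h and 37.5% at 5.0 h, with target ahead, and holds that “any lag is short”; at 12 min it thus puts a number where I give none.

The flask gives 53.7% at 12 min, 40.3% at 1.0 h and 37.2% at 5.0 h, with target ahead at 21.8% against 12.9%.

    starting material → intermediate (k = 0.00430 /min)
    first nucleophile + intermediate → target (k = 130 /M/min)
    second nucleophile + intermediate → other capture product (k = 13.0 /M/min)
    intermediate → solvolysis product (k = 37.0 /min)
    2 first nucleophile → homo dimer (k = 0.0510 /M/min)
    gas ⇌ first nucleophile, rate k6*(csat - [first nucleophile]) (kL = 0.120 /min)

In this flask other capture product leads until 0.265 h, when each stands at 1.36%. Held against ρ = 0.606, the flask's ratio is 0.592 at 5.0 h, but at 12 min it is 1.16, twice ρ. For the neighbouring flask with 2.5 M of second nucleophile, s gives a ratio of 1.51 and a share of 60.2%, and that flask gives 59.7% at 5.0 h.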